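**Retrosynthetic overview**
- The target comes from its 2-(trimethylsilyl)ethyl ester by fluoride cleavage (indene numbering throughout: C4 carries CO2H, C5 the styryl group, C7 the ring methyl).
- Both rings close in one step: an intramolecular Diels–Alder reaction of a linear (4R,6R)-tetraenyl ketone forms the cyclohexene (bonds C3a–C7a and C4–C5) while the keto tether becomes the cyclopentanone; this sets C3a, C4, C5 and C7a.
- The linear ketone comes from 2,4-dibromopentan-3-one used twice as an enolonium (α-keto cation) equivalent: each α-carbon is joined to an alkenyl-metal nucleophile by nickel-catalysed stereoconvergent coupling, and the chiral catalyst sets both CHMe centres (C1 and C3).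
- The acrylate arm comes from diethyl ethylmalonate and iodoform; the trienyl arm comes from propargyl alcohol by carboalumination/iodination, formyl-Wittig and Horner–Wadsworth–Emmons olefination.

Assumption: 2,4-dibromopentan-3-one and 2-(triphenylphosphoranylidene)butanal are bought, and the (S,S) antipode written for Ph-pybox is taken to give the R centre; if the first coupling shows the opposite sense, the mirror-image ligand is used and nothing else changes.

**Step 1**
Reactants: 1 diethyl ethylmalonate; 2 iodoform
Product: 3 diethyl 2-(diiodomethyl)-2-ethylpropanedioate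
Conditions: NaH, Et2O, reflux
Reagents that add atoms: none
Why: C-alkylation of the sodium malonate by iodoform (diiodomethylation of an alkylmalonate, a known reaction type); no stereocentre is formed.

**Step 2**
Reactants: 3 diethyl 2-(diiodomethyl)-2-ethylpropanedioate
Product: 4 (E)-2-ethyl-3-iodoprop-2-enoic acid
Conditions: KOH, EtOH/H2O, reflux; then aq. HCl
Reagents that add atoms: potassium hydroxide, [K+].[OH-]
Why: Saponification of both esters followed by decarboxylative anti-elimination of iodide (Grob-type fragmentation) gives the E-iodoacrylic acid, with iodine trans to the remaining carboxyl group.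

**Step 3**
Reactants: 4 (E)-2-ethyl-3-iodoprop-2-enoic acid; 5 2-(trimethylsilyl)ethanol
Product: 6 2-(trimethylsilyl)ethyl (E)-2-ethyl-3-iodoprop-2-enoate
Conditions: EDC·HCl, DMAP (cat.), CH2Cl2, 0→25 °C
Reagents that add atoms: none
Why: Steglich esterification (carbodiimide activation, DMAP acyl transfer); the alkenyl iodide and its E geometry are untouched, and the ester chosen can later be removed without attack at a very hindered carbonyl.

**Step 4**
Reactants: 6 2-(trimethylsilyl)ethyl (E)-2-ethyl-3-iodoprop-2-enoate; 7 2,4-dibromopentan-3-one (dl/meso mixture)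
Product: 9 2-(trimethylsilyl)ethyl (2E,4R)-6-bromo-2-ethyl-4-methyl-5-oxohept-2-enoate (both C6 epimers), via alkenyl-ZnI reagent 8 (not isolated)
Conditions: Zn dust, LiCl, THF, 25 °C, decant from Zn; then 7 (3 equiv), NiCl2(MeOCH2CH2OMe) (10 mol %), (S,S)-Ph-pybox (13 mol %), DME/THF, −30 °C
Reagents that add atoms: none
Why: Proposed new method: the α-bromo ketone carbon serves as an enolonium equivalent and is joined to a carbon nucleophile, since monovalent nickel abstracts bromine to give a planar α-keto radical that the chiral alkenyl-nickel complex formed from 8 captures before reductive elimination from trivalent nickel, so the catalyst alone sets the 4R centre whatever the configuration of 7, while three equivalents of 7 hold back double coupling and the untouched CHBr centre stays a mixture that step 8 converges; the closest known reaction type is the nickel/pybox or bis(oxazoline) stereoconvergent Negishi coupling of racemic α-bromo ketones with arylzinc and alkenylzirconium reagents.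

**Step 5**
Reactants: 10 prop-2-yn-1-ol; 11 trimethylaluminium
Product: 13 (E)-3-iodo-2-methylprop-2-en-1-ol, via alkenyl-AlMe2 species 12 (not isolated)
Conditions: Me3Al (3 equiv), Cp2ZrCl2 (0.25 equiv), CH2Cl2, 0→25 °C; then I2, THF, −30→0 °C
Reagents that add atoms: iodine, II
Why: Zirconium-catalysed Negishi carboalumination adds methyl and aluminium syn across the alkyne with methyl on the internal carbon, and iodinolysis with retention gives the E-iodide.

**Step 6**
Reactants: 13 (E)-3-iodo-2-methylprop-2-en-1-ol; 14 2-(triphenylphosphoranylidene)butanal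
Product: 16 (2E,4E)-2-ethyl-5-iodo-4-methylpenta-2,4-dienal, via iodoenal 15 (not isolated)
Conditions: MnO2, CH2Cl2, 25 °C, filter; then 14, PhMe, 80 °C
Reagents that add atoms: none
Why: Allylic oxidation by MnO2 then Wittig olefination with the stabilised formyl ylide, which is E-selective and stops after one homologation because the α-branched dienal is much less electrophilic than 15.

**Step 7**
Reactants: 16 (2E,4E)-2-ethyl-5-iodo-4-methylpenta-2,4-dienal; 17 diethyl benzylphosphonate
Product: 18 [(1E,3E,5E)-3-ethyl-6-iodo-5-methylhexa-1,3,5-trien-1-yl]benzene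
Conditions: NaH, THF, 0→25 °C
Reagents that add atoms: none
Why: Horner–Wadsworth–Emmons olefination with the benzylphosphonate anion is E-selective for the new styrenyl double bond; the dienal has no acidic α-hydrogen and the alkenyl iodide is inert to the phosphonate anion.

**Step 8**
Reactants: 18 [(1E,3E,5E)-3-ethyl-6-iodo-5-methylhexa-1,3,5-trien-1-yl]benzene; 9 2-(trimethylsilyl)ethyl (2E,4R)-6-bromo-2-ethyl-4-methyl-5-oxohept-2-enoate
Product: 22 2-(trimethylsilyl)ethyl (1R,3R,3aS,4S,5R,7aS)-4,5-diethyl-1,3,7-trimethyl-2-oxo-5-[(E)-2-phenylethenyl]-2,3,3a,4,5,7a-hexahydro-1H-indene-4-carboxylate, via trienyl-Li 19 (not isolated), via trienyl-ZrCp2Cl 20 (not isolated), via linear tetraenyl ketone 21 (not isolated)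
Conditions: 18 (1.5 equiv), t-BuLi (3.0 equiv), Et2O, −78 °C; Cp2ZrCl2 (1.5 equiv), THF, −78→0 °C; then 9 (1.0 equiv), NiCl2(MeOCH2CH2OMe) (10 mol %), Ph-BOX (12 mol %, one antipode, chosen for the 6R centre of 21), diglyme/THF, 10 °C; then PhMe, 25→60 °C
Reagents that add atoms: none
Why: Proposed new method: iodine–lithium exchange and transmetalation give the alkenylzirconocene with retention of geometry, a second enolonium-type nickel-catalysed stereoconvergent alkenylation (bromine abstraction to the α-keto radical, capture by the chiral alkenyl-nickel complex, reductive elimination from trivalent nickel) sets the 6R centre of 21, and the (4R,6R) ketone, whose two allylic CHMe centres both minimise A(1,3) strain in the same trans-fused transition state, then undergoes intramolecular Diels–Alder reaction of the E,E-diene with the E-enoate to set C3a, C4, C5 and C7a at once; the closest known reaction types are the nickel/bis(oxazoline) asymmetric coupling of racemic α-bromo ketones with alkenylzirconium reagents and the ketone-tethered intramolecular Diels–Alder reaction of spiculoic-type tetraenes.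

**Step 9**
Reactants: 22 2-(trimethylsilyl)ethyl (1R,3R,3aS,4S,5R,7aS)-4,5-diethyl-1,3,7-trimethyl-2-oxo-5-[(E)-2-phenylethenyl]-2,3,3a,4,5,7a-hexahydro-1H-indene-4-carboxylate
Product: 23 Dinorspiculoic acid A, (1R,3R,3aS,4S,5R,7aS)-4,5-diethyl-1,3,7-trimethyl-2-oxo-5-[(E)-2-phenylethenyl]-2,3,3a,4,5,7a-hexahydro-1H-indene-4-carboxylic acid
Conditions: Bu4NF (3 equiv), THF, 0→25 °C; aq. NH4Cl
Reagents that add atoms: none
Why: Fluoride attack at silicon triggers β-elimination of ethene and Me3SiF (fluoride-induced fragmentation of a 2-silylethyl ester), so the ester between two quaternary carbons is cleaved without attack at its carbonyl, and no stereocentre is touched because both α-keto centres already sit in the all-trans arrangement.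

**Compound list**
1 | diethyl ethylmalonate | CCOC(=O)C(CC)C(=O)OCC | starting material
2 | iodoform | IC(I)I | starting material
3 | diethyl 2-(diiodomethyl)-2-ethylpropanedioate | CCOC(=O)C(CC)(C(I)I)C(=O)OCC | intermediate
4 | (E)-2-ethyl-3-iodoprop-2-enoic acid | CC/C(=C\I)C(=O)O | intermediate
5 | 2-(trimethylsilyl)ethanol | C[Si](C)(C)CCO | starting material
6 | 2-(trimethylsilyl)ethyl (E)-2-ethyl-3-iodoprop-2-enoate | CC/C(=C\I)C(=O)OCC[Si](C)(C)C | intermediate
7 | 2,4-dibromopentan-3-one (dl/meso mixture) | CC(Br)C(=O)C(C)Br | starting material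
8 | iodo{(E)-2-ethyl-3-oxo-3-[2-(trimethylsilyl)ethoxy]prop-1-enyl}zinc (alkenyl-ZnI reagent) | CC/C(=C\[Zn]I)C(=O)OCC[Si](C)(C)C | intermediate
9 | 2-(trimethylsilyl)ethyl (2E,4R)-6-bromo-2-ethyl-4-methyl-5-oxohept-2-enoate (both C6 epimers) | CC/C(=C\[C@@H](C)C(=O)C(C)Br)C(=O)OCC[Si](C)(C)C | intermediate
10 | prop-2-yn-1-ol | C#CCO | starting material
11 | trimethylaluminium | C[Al](C)C | starting material
12 | dimethyl[(E)-3-(dimethylalumanyloxy)-2-methylprop-1-enyl]alumane (alkenyl-AlMe2 species) | C[Al](C)OC/C(C)=C/[Al](C)C | intermediate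
13 | (E)-3-iodo-2-methylprop-2-en-1-ol | OC/C(C)=C/I | intermediate
14 | 2-(triphenylphosphoranylidene)butanal | CCC(C=O)=P(c1ccccc1)(c1ccccc1)c1ccccc1 | starting material
15 | (E)-3-iodo-2-methylprop-2-enal | O=C/C(C)=C/I | intermediate
16 | (2E,4E)-2-ethyl-5-iodo-4-methylpenta-2,4-dienal | O=C/C(CC)=C/C(C)=C/I | intermediate
17 | diethyl benzylphosphonate | CCOP(=O)(Cc1ccccc1)OCC | starting material
18 | [(1E,3E,5E)-3-ethyl-6-iodo-5-methylhexa-1,3,5-trien-1-yl]benzene | I/C=C(C)/C=C(CC)/C=C/c1ccccc1 | intermediate
19 | [(1E,3E,5E)-4-ethyl-2-methyl-6-phenylhexa-1,3,5-trien-1-yl]lithium (trienyl-Li) | [Li]/C=C(C)/C=C(CC)/C=C/c1ccccc1 | intermediate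
20 | chlorobis(cyclopentadienyl)[(1E,3E,5E)-4-ethyl-2-methyl-6-phenylhexa-1,3,5-trien-1-yl]zirconium (trienyl-ZrCp2Cl) | Cl[Zr](C1C=CC=C1)(C1C=CC=C1)/C=C(C)/C=C(CC)/C=C/c1ccccc1 | intermediate
21 | 2-(trimethylsilyl)ethyl (2E,4R,6R,7E,9E,11E)-2,10-diethyl-4,6,8-trimethyl-5-oxo-12-phenyldodeca-2,7,9,11-tetraenoate | CC/C(=C\[C@@H](C)C(=O)[C@H](C)/C=C(C)/C=C(CC)/C=C/c1ccccc1)C(=O)OCC[Si](C)(C)C | intermediate
22 | 2-(trimethylsilyl)ethyl (1R,3R,3aS,4S,5R,7aS)-4,5-diethyl-1,3,7-trimethyl-2-oxo-5-[(E)-2-phenylethenyl]-2,3,3a,4,5,7a-hexahydro-1H-indene-4-carboxylate | CC[C@@]1(/C=C/c2ccccc2)C=C(C)[C@H]2[C@@H]([C@@H](C)C(=O)[C@@H]2C)[C@]1(CC)C(=O)OCC[Si](C)(C)C | intermediate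
23 | Dinorspiculoic acid A | CC[C@@]1(/C=C/c2ccccc2)C=C(C)[C@H]2[C@@H]([C@@H](C)C(=O)[C@@H]2C)[C@]1(CC)C(=O)O | target

**Totals**
Total step count: 9. Longest linear sequence: 6 steps (steps 1, 2, 3, 4, 8, 9).

**Three steps most likely to fail**

Step 8 (coupling of the fragile trienyl reagent with the functionalised, C–H-acidic bromo ketone 9, then the cycloaddition). The fallback sets out from 7 and 18 and comes back at 22. The order of the two alkenylations is reversed so that the trienyl reagent meets only the simplest bromo ketone. Reagent 20, made from 18 as in step 8, is coupled with three equivalents of 7 under the same nickel/bis(oxazoline) conditions, with the ligand antipode chosen to give (4R,5E,7E,9E)-2-bromo-8-ethyl-4,6-dimethyl-10-phenyldeca-5,7,9-trien-3-one F3. This is then coupled with zinc reagent 8 under the step 4 conditions to give 21, which cyclises on warming to 22.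

Step 4 (formation and transmetalation of the electron-poor alkenylzinc reagent, and mono-coupling of a dibromo ketone). The fallback sets out from 6 and 7 and comes back at 9. The organozinc reagent is dropped and iodide 6 is joined directly to 7 in a nickel-catalysed enantioconvergent reductive cross-electrophile coupling (NiBr2(MeOCH2CH2OMe), chiral bis(oxazoline), Mn powder, DMA, 0 °C). Here the alkenyl-nickel species arises by oxidative addition of 6 and captures the α-keto radical from 7; no new compound is made (F0).

Step 6 (volatile, unstable iodoenal 15 and a sluggish formyl ylide). The fallback sets out from 13 and comes back at 16. MnO2 oxidation is run in the presence of the more reactive ethyl 2-(triphenylphosphoranylidene)butanoate, which traps 15 at once as ethyl (2E,4E)-2-ethyl-5-iodo-4-methylpenta-2,4-dienoate F1. Reduction with i-Bu2AlH at −78 °C gives (2E,4E)-2-ethyl-5-iodo-4-methylpenta-2,4-dien-1-ol F2, and MnO2 oxidation returns dienal 16.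

**Further compounds**
F0 | step 4 | none | none
F1 | step 6 | ethyl (2E,4E)-2-ethyl-5-iodo-4-methylpenta-2,4-dienoate | CCOC(=O)/C(CC)=C/C(C)=C/I
F2 | step 6 | (2E,4E)-2-ethyl-5-iodo-4-methylpenta-2,4-dien-1-ol | OC/C(CC)=C/C(C)=C/I
F3 | step 8 | (4R,5E,7E,9E)-2-bromo-8-ethyl-4,6-dimethyl-10-phenyldeca-5,7,9-trien-3-one (both C2 epimers) | CC(Br)C(=O)[C@H](C)/C=C(C)/C=C(CC)/C=C/c1ccccc1
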